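**Plan**

1. Numbering follows the abyssomicins: C1 lactone C=O, C2, C3 enol carbon, C4(Me), C5, C6(Me), C7 ketone, C8, C9. The cyclohexane is C10–C15, with C11–OH, C12(Me)–O, C13–CH2OH, C14H2 and C15–O(lactone). C16 is the quaternary carbon that carries the ether oxygen.
2. Cuts, in order: C8–C16 (transannular Michael), C8=C9 (metathesis), C2–C3 (tetronate anion plus aldehyde), the C1–C2 unit (ketenylidene ylide on an α-hydroxy lactone), and C9–C10 (formaldehyde aldol). Last, the C12–C13 bond of the cyclohexanone is moved back to C11–C13, which leaves a cyclopentane.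
3. Enabling feature: in ring C10–C15 the pair C11(OH)/C12(Me)(O-ether) is an α-alkoxy ketone retron. The ether oxygen is tied through C16 to C15, 1,4 across the ring. A 1-acetylcyclopentanol (ring C10-C11-C13-C14-C15) whose acetyl C12=O is held as a bridged lactol by the C16 hydroxyl can therefore take C12 into the ring by a semipinacol shift.
4. Forward ring order: cyclopentane (Pd-trimethylenemethane [3+2]), then 3-oxabicyclo[3.2.1]octane lactol, then 2-oxabicyclo[2.2.2]octanone (ring expansion), then tetronate, then the 11-membered macrocycle, then cyclopentane and cyclooctane together (reductive transannular Michael).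
5. Stereochemistry: (S)-5-methylbutenolide sets C13 and is then erased. Anti-face oxidations set the temporary C11 carbinol and C15. The tether sets C12. Aldol and directed reduction set C10 and C11. Enzymatic desymmetrisation of a meso diol sets C4 and C6. The cage sets C16 and C8.

Key step: step 7

Assumption: (S)-5-methylfuran-2(5H)-one (1) and meso-2,4-dimethylglutaric anhydride (23) are taken as catalogue compounds.

**Step 1**
Reactants: 1 (S)-5-methylfuran-2(5H)-one; 2 2-[(trimethylsilyl)methyl]allyl acetate
Product: 3 (3S,3aR,6aS)-3-methyl-5-methylidenehexahydro-1H-cyclopenta[c]furan-1-one (cis-fused; methyl anti to the new ring)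
Conditions: Pd(OAc)2 (5 mol %), P(Oi-Pr)3 (30 mol %), toluene, 100 °C
Reagents that add atoms: none
Why: Palladium–trimethylenemethane [3+2] cycloaddition to an electron-poor butenolide, in which the zwitterion should add anti to the 5-methyl group and the lactone enforces the cis fusion, so that C13 (and for the time being C11) is set from the lactate-type centre.

**Step 2**
Reactants: 3 bicyclic lactone
Product: 4 (1S)-1-[(1R,2S)-2-(hydroxymethyl)-4-methylidenecyclopentyl]ethan-1-ol
Conditions: LiAlH4, THF, 0 °C
Reagents that add atoms: none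
Why: Exhaustive hydride reduction of a lactone to the diol, which touches no stereocentre and removes the acceptor from C13, as the migrating carbon of step 7 must be electron-rich.

**Step 3**
Reactants: 4 diol
Product: 5 primary TIPS ether of 4 (secondary alcohol free)
Conditions: TIPSCl, imidazole, CH2Cl2, 0 °C
Reagents that add atoms: triisopropylsilyl chloride CC(C)[Si](Cl)(C(C)C)C(C)C
Why: Chemoselective silylation of the primary over the secondary alcohol with a bulky chloride, the TIPS group being chosen because it resists Lewis acid (step 7) and has no arene for RuO4 to attack (step 8).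

**Step 4**
Reactants: 5 TIPS ether alcohol
Product: 6 cis-1-acetyl-4-methylidene-2-[(triisopropylsilyloxy)methyl]cyclopentane
Conditions: Dess–Martin periodinane, NaHCO3, CH2Cl2, rt
Reagents that add atoms: none
Why: Dess–Martin oxidation of the secondary alcohol to the methyl ketone, which erases the lactate-type centre after it has done its work.

**Step 5**
Reactants: 6 methyl ketone
Product: 8 1-acetylcyclopentan-1-ol (α-ketol; OH trans and acetyl cis to the neighbouring CH2OTIPS), via hydroperoxide 7 (not isolated)
Conditions: KOt-Bu, O2, P(OEt)3, THF/t-BuOH, −20 °C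
Reagents that add atoms: dioxygen O=O
Why: Enolate autoxidation with in situ phosphite reduction (the classical 17α-hydroxylation of 20-oxo steroids), in which the more substituted enolate should trap O2 on the face anti to CH2OTIPS and so place the acetyl group cis to it.

**Step 6**
Reactants: 8 α-ketol
Product: 10 2-methyl-7-[(triisopropylsilyloxy)methyl]-3-oxabicyclo[3.2.1]octane-1,2,5-triol (bridged lactol; anomers at C12), via keto-triol 9 (not isolated)
Conditions: OsO4 (2 mol %), NMO, acetone/H2O, rt
Reagents that add atoms: osmium tetroxide O=[Os](=O)(=O)=O; N-methylmorpholine N-oxide C[N+]1([O-])CCOCC1; water O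
Why: Upjohn dihydroxylation of the 1,1-disubstituted alkene from the face opposite the cis acetyl and CH2OTIPS groups sets C15, and the new primary alcohol, now cis to the acetyl group, should close onto the ketone (6-exo-trig hemiketalisation).

**Step 7**
Reactants: 10 bridged lactol
Product: 12 4-hydroxy-1-methyl-7-[(triisopropylsilyloxy)methyl]-2-oxabicyclo[2.2.2]octan-6-one, via oxocarbenium ion 11 (not isolated)
Conditions: Sc(OTf)3 (10 mol %), 4 Å MS, MeNO2/CH2Cl2, 0 °C to rt
Reagents that add atoms: none
Why: Proposed new method: the Lewis acid ionises the hemiketal to the bridged oxocarbenium ion 11 (C12=O+ inside the 3-oxabicyclo[3.2.1]octane), and the adjacent bridgehead carbinol C11–OH then drives a semipinacol 1,2-shift of C13 from C11 to C12, so that the cyclopentane C10-C11-C13-C14-C15 takes up C12 and becomes the cyclohexanone C10–C15 with loss of the O–H proton. The closest known reaction types are the acid-promoted acyloin (D-homoannulation) rearrangement of 1-acetylcyclopentanols and oxonium-ion-initiated pinacol ring expansions; new is that the ketone is activated by a hydroxyl group held across the ring, which stays behind as the ether bridge. No ring is closed by attack of a chain end: the bicyclo[3.2.1] to bicyclo[2.2.2] Wagner–Meerwein shift turns the lactol ring (closed in step 6, 6-exo-trig) and the five-membered carbocycle into the three six-membered rings of the 2-oxabicyclo[2.2.2]octane. C12 becomes a bridgehead, so its configuration is dictated by the O–C16–C15 tether, and C13 migrates with retention and keeps the configuration of step 1. The step needs migration of C13 and not of C10: the C11–C13 bond is the axial two-carbon bridge on the chair-like lactol ring and lies parallel to the empty orbital at C12, whereas C11–C10 lies near the oxocarbenium plane, and C13 is the more substituted carbon and carries no acceptor. Removal of water by the sieves and the low basicity of the α-alkoxy ketone should keep the shift from reverting.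

**Step 8**
Reactants: 12 bicyclic keto ether
Product: 13 4-hydroxy-1-methyl-7-[(triisopropylsilyloxy)methyl]-2-oxabicyclo[2.2.2]octane-3,6-dione
Conditions: RuCl3·xH2O (5 mol %), NaIO4, MeCN/EtOAc/H2O, rt
Reagents that add atoms: sodium periodate [Na+].[O-]I(=O)(=O)=O
Why: Ruthenium tetroxide oxidation of an ether CH2 to the lactone, C16 being the only CH2 next to a dialkyl ether oxygen (C12 is quaternary), while ketone, tertiary alcohol and alkyl silyl ether tolerate the reagent.

**Step 9**
Reactants: 13 α-hydroxy keto lactone
Product: 15 C11-keto tetronate (2-oxabicyclo[2.2.2]octanone with the butenolide O–C1(=O)–C2H=C16 fused on C15–C16), via ester ylide 14 (not isolated)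
Conditions: Ph3P=C=C=O, toluene, 110 °C
Reagents that add atoms: (triphenylphosphoranylidene)ketene O=C=C=P(c1ccccc1)(c1ccccc1)c1ccccc1
Why: Bestmann-ylide tetronate synthesis from an α-hydroxy ester, in which the tertiary hydroxyl adds to the cumulated ylide and ester ylide 14 olefinates the neighbouring lactone carbonyl by intramolecular Wittig reaction (five-membered ring), the C11 ketone being out of reach because O–C15–C10–C11 is antiperiplanar.

**Step 10**
Reactants: 15 keto tetronate
Product: 17 C10-hydroxymethyl ketone (CH2OH on the face turned to the O–C16 bridge), via lithium enolate 16 (not isolated)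
Conditions: LiHMDS, THF, −78 °C; then monomeric CH2O in THF
Reagents that add atoms: formaldehyde C=O
Why: Lithium enolate aldol (hydroxymethylation), in which only C10 can be deprotonated (C12 is quaternary and β-elimination would give a bridgehead alkene) and the electrophile should enter from the face next to the flat C16=C2 bridge rather than the C14H2 bridge, which is also the more stable arrangement at this epimerisable centre.

**Step 11**
Reactants: 17 β-hydroxy ketone
Product: 18 C9,C11-diol (C11–OH trans to C9 and anti to the ether oxygen)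
Conditions: Me4NBH(OAc)3, MeCN/AcOH, −30 °C
Reagents that add atoms: none
Why: Saksena–Evans hydroxyl-directed reduction, in which boron bound to the C9 hydroxyl delivers hydride to the same face of the C11 carbonyl and so sets the C11 carbinol as in the target.

**Step 12**
Reactants: 18 diol
Product: 20 C9-OTES C11-OTBS bis-silyl ether, via mono-TES ether 19 (not isolated)
Conditions: TESCl, imidazole, CH2Cl2, −20 °C; then TBSOTf, 2,6-lutidine, 0 °C
Reagents that add atoms: triethylsilyl chloride CC[Si](Cl)(CC)CC; tert-butyldimethylsilyl triflate CC(C)(C)[Si](C)(C)OS(=O)(=O)C(F)(F)F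
Why: One-pot sequential silylation that uses the rate difference between the primary and the hindered secondary alcohol to place a labile and a robust group.

**Step 13**
Reactants: 20 bis-silyl ether
Product: 21 C9 aldehyde
Conditions: (COCl)2, DMSO, CH2Cl2, −78 to −40 °C; then Et3N
Reagents that add atoms: none
Why: Swern oxidation run directly on the silyl ether, since primary TES ethers are cleaved and oxidised by the chlorosulfonium salt while TBS and TIPS ethers survive.

**Step 14**
Reactants: 21 aldehyde
Product: 22 C10-vinyl tetronate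
Conditions: MePPh3Br, KHMDS, THF, −78 to 0 °C
Reagents that add atoms: methyltriphenylphosphonium bromide C[P+](c1ccccc1)(c1ccccc1)c1ccccc1.[Br-]
Why: Wittig methylenation at low temperature, fast enough on an aldehyde to avoid epimerisation at C10 or β-elimination of the silyloxy group, the vinylogous carbonate carbonyl being inert.

**Step 15**
Reactants: 23 meso-2,4-dimethylglutaric anhydride
Product: 24 meso-(2R,4S)-2,4-dimethylpentane-1,5-diol
Conditions: LiAlH4, THF, 0 °C to rt
Reagents that add atoms: none
Why: Hydride reduction of a cyclic anhydride to the diol without touching the methyl-bearing centres.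

**Step 16**
Reactants: 24 meso diol
Product: 25 (2S,4R)-5-hydroxy-2,4-dimethylpentyl acetate
Conditions: Amano lipase AK, vinyl acetate, THF, rt
Reagents that add atoms: vinyl acetate C=COC(C)=O
Why: Lipase-catalysed enantiotopos-selective acetylation (desymmetrisation of a meso diol) with an irreversible acyl donor, which fixes the absolute configuration of C4 and C6.

**Step 17**
Reactants: 25 monoacetate
Product: 26 (2S,4R)-2,4-dimethyl-5-oxopentyl acetate
Conditions: Dess–Martin periodinane, NaHCO3, CH2Cl2, rt
Reagents that add atoms: none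
Why: Dess–Martin oxidation under buffered conditions, which should not epimerise the α-methyl aldehyde.

**Step 18**
Reactants: 26 aldehyde acetate
Product: 27 (2S,4R)-2,4-dimethylhept-6-ene-1,5-diol (C5 epimers)
Conditions: vinylmagnesium bromide (4 equiv), THF, −78 to 0 °C
Reagents that add atoms: vinylmagnesium bromide C=C[Mg]Br
Why: Grignard 1,2-addition to the aldehyde with concomitant removal of the acetate by excess reagent, the new carbinol (C7) being oxidised later so that its configuration does not matter.

**Step 19**
Reactants: 27 diol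
Product: 28 bis-TES ether of 27
Conditions: TESCl, imidazole, DMF, 0 °C
Reagents that add atoms: triethylsilyl chloride CC[Si](Cl)(CC)CC
Why: Standard silylation of both alcohols to set up the selective oxidation of step 20.

**Step 20**
Reactants: 28 bis-TES ether
Product: 29 (2S,4R)-2,4-dimethyl-5-(triethylsilyloxy)hept-6-enal (C5 epimers)
Conditions: (COCl)2, DMSO, CH2Cl2, −78 to −40 °C; then Et3N
Reagents that add atoms: none
Why: Swern oxidation directly on the silyl ether, selective for the primary TES ether over the secondary one.

**Step 21**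
Reactants: 22 vinyl tetronate; 29 aldehyde
Product: 31 C3 carbinol diene (epimers at C3 and C7), via lithiated tetronate 30 (not isolated)
Conditions: LDA, THF, −78 °C; then 29
Reagents that add atoms: none
Why: Deprotonation of a 4-alkoxybutenolide at its α-vinylic position C2 and 1,2-addition to an aldehyde, the standard way to 3-acyl tetronate precursors, with carbinol epimers that converge in step 23.

**Step 22**
Reactants: 31 diene
Product: 32 11-membered (E)-C8=C9 macrocycle
Conditions: Grubbs second-generation catalyst (10 mol %), CH2Cl2 (1 mM), 40 °C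
Reagents that add atoms: none
Why: Ring-closing metathesis of two monosubstituted alkenes under high dilution, a ring size and substitution pattern with close precedent in this family of macrocycles.

**Step 23**
Reactants: 32 macrocycle
Product: 33 C3,C7-dioxo (E)-enone macrocycle
Conditions: IBX, DMSO, rt
Reagents that add atoms: none
Why: IBX oxidation of the C3 carbinol together with the known IBX-mediated oxidative cleavage of a TES ether (allylic C7) to the ketone, under which TBS and TIPS ethers persist.

**Step 24**
Reactants: 33 enone macrocycle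
Product: 35 bis-silylated abyssomicin O (C11-OTBS; 13-CH2OTIPS), via C7–C8 enolate 34 (not isolated)
Conditions: L-Selectride, THF, −78 to 0 °C; aq NH4Cl
Reagents that add atoms: none
Why: Conjugate reduction of the enone gives the regiodefined enolate 34, which should add transannularly to C16 of the acyl tetronate (5-exo-trig Michael, closing cyclopentane and cyclooctane at once, a reaction type known for this macrocycle class), the C9–C10 tether fixing the face of C16 and the cis ring fusion fixing the still epimerisable C8.

**Step 25**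
Reactants: 35 protected product
Product: 36 abyssomicin O
Conditions: HF·pyridine, THF, 0 °C to rt
Reagents that add atoms: none
Why: Acidic fluoride desilylation removes both silyl ethers without the base that could trigger a retro-Michael opening of the cage.

**Compound list**

1 | (S)-5-methylfuran-2(5H)-one | C[C@@H]1OC(=O)C=C1 | starting material
2 | 2-[(trimethylsilyl)methyl]allyl acetate | CC(=O)OCC(=C)C[Si](C)(C)C | starting material
3 | cis-fused methylidene bicyclic lactone | C[C@@H]1OC(=O)[C@H]2CC(=C)C[C@@H]12 | intermediate
4 | diol | C[C@H](O)[C@@H]1CC(=C)C[C@@H]1CO | intermediate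
5 | primary TIPS ether | C[C@H](O)[C@@H]1CC(=C)C[C@@H]1CO[Si](C(C)C)(C(C)C)C(C)C | intermediate
6 | methyl ketone | CC(=O)[C@@H]1CC(=C)C[C@@H]1CO[Si](C(C)C)(C(C)C)C(C)C | intermediate
7 | α-hydroperoxy ketone (not isolated) | CC(=O)[C@]1(OO)CC(=C)C[C@@H]1CO[Si](C(C)C)(C(C)C)C(C)C | intermediate
8 | α-ketol | CC(=O)[C@]1(O)CC(=C)C[C@@H]1CO[Si](C(C)C)(C(C)C)C(C)C | intermediate
9 | open keto-triol (not isolated) | CC(=O)[C@]1(O)C[C@](O)(CO)C[C@@H]1CO[Si](C(C)C)(C(C)C)C(C)C | intermediate
10 | bridged lactol (3-oxabicyclo[3.2.1]octane) | O[C@@]12C[C@H](CO[Si](C(C)C)(C(C)C)C(C)C)[C@@](O)(C1)C(C)(O)OC2 | intermediate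
11 | bridged oxocarbenium ion (not isolated) | O[C@@]12C[C@H](CO[Si](C(C)C)(C(C)C)C(C)C)[C@@](O)(C1)C(C)=[O+]C2 | intermediate
12 | 2-oxabicyclo[2.2.2]octan-6-one | O[C@]12C[C@H](CO[Si](C(C)C)(C(C)C)C(C)C)[C@](C)(OC1)C(=O)C2 | intermediate
13 | keto lactone | O[C@]12C[C@H](CO[Si](C(C)C)(C(C)C)C(C)C)[C@](C)(OC1=O)C(=O)C2 | intermediate
14 | ester ylide (not isolated) | O=C(C=P(c1ccccc1)(c1ccccc1)c1ccccc1)O[C@]12C[C@H](CO[Si](C(C)C)(C(C)C)C(C)C)[C@](C)(OC1=O)C(=O)C2 | intermediate
15 | keto tetronate | O=C1O[C@]23C[C@H](CO[Si](C(C)C)(C(C)C)C(C)C)[C@](C)(OC2=C1)C(=O)C3 | intermediate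
16 | lithium enolate (not isolated) | O=C1O[C@]23C[C@H](CO[Si](C(C)C)(C(C)C)C(C)C)[C@](C)(OC2=C1)C(O[Li])=C3 | intermediate
17 | C10-hydroxymethyl ketone | O=C1O[C@]23C[C@H](CO[Si](C(C)C)(C(C)C)C(C)C)[C@](C)(OC2=C1)C(=O)[C@@H]3CO | intermediate
18 | C9,C11-diol | O=C1O[C@]23C[C@H](CO[Si](C(C)C)(C(C)C)C(C)C)[C@](C)(OC2=C1)[C@@H](O)[C@@H]3CO | intermediate
19 | mono-TES ether (not isolated) | O=C1O[C@]23C[C@H](CO[Si](C(C)C)(C(C)C)C(C)C)[C@](C)(OC2=C1)[C@@H](O)[C@@H]3CO[Si](CC)(CC)CC | intermediate
20 | TES/TBS bis-ether | O=C1O[C@]23C[C@H](CO[Si](C(C)C)(C(C)C)C(C)C)[C@](C)(OC2=C1)[C@@H](O[Si](C)(C)C(C)(C)C)[C@@H]3CO[Si](CC)(CC)CC | intermediate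
21 | C9 aldehyde | O=C1O[C@]23C[C@H](CO[Si](C(C)C)(C(C)C)C(C)C)[C@](C)(OC2=C1)[C@@H](O[Si](C)(C)C(C)(C)C)[C@@H]3C=O | intermediate
22 | C10-vinyl tetronate | O=C1O[C@]23C[C@H](CO[Si](C(C)C)(C(C)C)C(C)C)[C@](C)(OC2=C1)[C@@H](O[Si](C)(C)C(C)(C)C)[C@@H]3C=C | intermediate
23 | meso-2,4-dimethylglutaric anhydride | O=C1OC(=O)[C@@H](C)C[C@H]1C | starting material
24 | meso-2,4-dimethylpentane-1,5-diol | OC[C@@H](C)C[C@@H](C)CO | intermediate
25 | (2S,4R)-5-hydroxy-2,4-dimethylpentyl acetate | CC(=O)OC[C@@H](C)C[C@@H](C)CO | intermediate
26 | (2S,4R)-2,4-dimethyl-5-oxopentyl acetate | CC(=O)OC[C@@H](C)C[C@@H](C)C=O | intermediate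
27 | (2S,4R)-2,4-dimethylhept-6-ene-1,5-diol | OC[C@@H](C)C[C@@H](C)C(O)C=C | intermediate
28 | bis-TES ether | CC[Si](CC)(CC)OC[C@@H](C)C[C@@H](C)C(O[Si](CC)(CC)CC)C=C | intermediate
29 | (2S,4R)-2,4-dimethyl-5-(triethylsilyloxy)hept-6-enal | O=C[C@@H](C)C[C@@H](C)C(O[Si](CC)(CC)CC)C=C | intermediate
30 | C2-lithiated tetronate (not isolated) | O=C1O[C@]23C[C@H](CO[Si](C(C)C)(C(C)C)C(C)C)[C@](C)(OC2=C1[Li])[C@@H](O[Si](C)(C)C(C)(C)C)[C@@H]3C=C | intermediate
31 | C3 carbinol diene | O=C1O[C@]23C[C@H](CO[Si](C(C)C)(C(C)C)C(C)C)[C@](C)(OC2=C1C(O)[C@@H](C)C[C@@H](C)C(O[Si](CC)(CC)CC)C=C)[C@@H](O[Si](C)(C)C(C)(C)C)[C@@H]3C=C | intermediate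
32 | (E)-macrocycle | C[C@@H]1C[C@H](C)C(O)C2=C3O[C@@]4(C)[C@@H](CO[Si](C(C)C)(C(C)C)C(C)C)C[C@]3(OC2=O)[C@@H](/C=C/C1O[Si](CC)(CC)CC)[C@@H]4O[Si](C)(C)C(C)(C)C | intermediate
33 | enone macrocycle | C[C@@H]1C[C@H](C)C(=O)C2=C3O[C@@]4(C)[C@@H](CO[Si](C(C)C)(C(C)C)C(C)C)C[C@]3(OC2=O)[C@@H](/C=C/C1=O)[C@@H]4O[Si](C)(C)C(C)(C)C | intermediate
34 | C7–C8 enolate (not isolated) | C[C@@H]1C[C@H](C)C(=O)C2=C3O[C@@]4(C)[C@@H](CO[Si](C(C)C)(C(C)C)C(C)C)C[C@]3(OC2=O)[C@@H](CC=C1O[Li])[C@@H]4O[Si](C)(C)C(C)(C)C | intermediate
35 | bis-silylated abyssomicin O | C[C@@H]1C[C@H](C)/C(O)=C2/C(=O)O[C@]34C[C@H](CO[Si](C(C)C)(C(C)C)C(C)C)[C@]5(C)O[C@]23[C@@H](C[C@H]4[C@@H]5O[Si](C)(C)C(C)(C)C)C1=O | intermediate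
36 | abyssomicin O | C[C@@H]1C[C@H](C)/C(O)=C2/C(=O)O[C@]34C[C@H](CO)[C@]5(C)O[C@]23[C@@H](C[C@H]4[C@@H]5O)C1=O | target

Total step count: 25. Longest linear sequence: 19 steps (steps 1–14 and 21–25).

**Steps most likely to fail**

1. **Step 7.**
   - *What may go wrong:* Ionisation may be diverted to the exocyclic enol ether or to loss of the silyl group. The shift may also be too slow, because little strain is released.

2. **Step 8.**
   - *What may go wrong:* C–H oxidation next to the electron-poor C15 may be slow. The transient α-hydroxy lactol may be cleaved by periodate. The CH2 of the silyl ether may be attacked.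
   - *Fallback (from 10 back to 13):* C16 is raised to the aldehyde level before the ring expansion. TEMPO/PhI(OAc)2 oxidises the primary alcohol of 10 through its open form to the bridged bis-lactol F1. Treatment with MeOH and CSA gives the bridged bis(methyl acetal) F2. Lewis acid ionises the more substituted C12 ketal and brings about the same shift, giving the 3-methoxy-2-oxabicyclo[2.2.2]octan-6-one F3. Oxidation of the cyclic acetal with mCPBA/BF3·OEt2 then gives 13.

3. **Step 24.**
   - *What may go wrong:* Hydride may attack another carbonyl group. The enolate may be protonated before it cyclises. Cyclisation may proceed through the macrocycle conformer that leads to the C8 epimer.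
   - *Fallback (from 33 back to 35):* The two events are separated and placed under thermodynamic control. Copper hydride conjugate reduction (Stryker reagent, wet benzene) gives the saturated C7 ketone macrocycle F4. DBU in toluene then equilibrates the enolates until the 5-exo transannular Michael adduct with the more stable cis ring fusion, 35, accumulates.

**Further compounds**

F1 | step 8 | bridged bis-lactol | O[C@@]12C[C@H](CO[Si](C(C)C)(C(C)C)C(C)C)[C@@](O)(C1)C(C)(O)OC2O
F2 | step 8 | bridged bis(methyl acetal) | O[C@@]12C[C@H](CO[Si](C(C)C)(C(C)C)C(C)C)[C@@](O)(C1)C(C)(OC)OC2OC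
F3 | step 8 | 3-methoxy-2-oxabicyclo[2.2.2]octan-6-one | O[C@]12C[C@H](CO[Si](C(C)C)(C(C)C)C(C)C)[C@](C)(OC1OC)C(=O)C2
F4 | step 24 | saturated C7 ketone macrocycle | C[C@@H]1C[C@H](C)C(=O)C2=C3O[C@@]4(C)[C@@H](CO[Si](C(C)C)(C(C)C)C(C)C)C[C@]3(OC2=O)[C@@H](CCC1=O)[C@@H]4O[Si](C)(C)C(C)(C)C
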